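**Plan**

1. Numbering used below (labdane style): ring A = C1–C5 and C10 (C2 carbinol, C4 gem‑dimethyl), ring B = C5–C10, C17 = the CH2OH carbon on C8, C11–C12 = ethylene link, C13–C16 = butenolide.
2. Enabling feature: the C2 oxygen is 1,3 to the quaternary C10, so ring A at the ketone level is a 3‑methylcyclohexenone with C10 as β‑carbon; the cis A/B fusion (H‑5 syn to the C10 methyl) is what a tether anchored at C5 delivers; C8=C9 carrying C17 is the enol triflate of a β‑keto ester.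
3. Cuts: butenolide ⇒ 3‑furyl; C2–OH and C17–OH ⇒ ketone and ester; C9–C10 (ring B, reductive Heck); C7–C8 (β‑keto ester alkylation); C6–C7 (iodomethyl addition to the C6 aldehyde); C5–C6 ([2,3] shift from a C1 carbinol).
4. Forward: ring A is bought; the C5 side chain is built, then the enone, then union with the furyl β‑keto ester, then ring B, then the reductions, then furan → butenolide.
5. Stereochemistry: one carbinol (C1) from CBS reduction, relayed to C5 by a suprafacial Still–Wittig shift; C6 by Felkin–Anh addition; C10 by the cis‑fusion constraint of the ring closure; C2 by hydride attack on the convex face.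

Key step: step 12

Assumption: 2,4,4‑trimethylcyclohex‑2‑en‑1‑one (1) is taken as a catalogue compound; otherwise it is one Robinson annulation away from isobutyraldehyde and ethyl vinyl ketone.

**Route**

Step 1
Reactants: 1 2,4,4‑trimethylcyclohex‑2‑en‑1‑one
Product: 2 (1S)‑2,4,4‑trimethylcyclohex‑2‑en‑1‑ol
Conditions: (R)‑2‑methyl‑CBS‑oxazaborolidine (10 mol %), BH3·SMe2, THF, −20 °C; MeOH, then aqueous work‑up
Reagents that add atoms: none
Why: Corey–Bakshi–Shibata reduction, in which the 2‑methylalkenyl arm acts as the large group, so the (R)‑catalyst should deliver hydride to the face that gives the 1S allylic alcohol, the only stereocenter set by catalysis.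

Step 2
Reactants: 2 (1S)‑2,4,4‑trimethylcyclohex‑2‑en‑1‑ol
Product: 3 tributyl({[(1S)‑2,4,4‑trimethylcyclohex‑2‑en‑1‑yl]oxy}methyl)stannane
Conditions: KH, THF, 0 °C; Bu3SnCH2I, 18‑crown‑6 (cat.), 0 °C → rt
Reagents that add atoms: tributyl(iodomethyl)stannane, CCCC[Sn](CCCC)(CCCC)CI
Why: Williamson etherification of the potassium alkoxide with the reactive primary iodide, which leaves the carbinol center untouched.

Step 3
Reactants: 3 tributyl({[(1S)‑2,4,4‑trimethylcyclohex‑2‑en‑1‑yl]oxy}methyl)stannane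
Product: 4 [(1R)‑2,6,6‑trimethylcyclohex‑2‑en‑1‑yl]methanol
Conditions: n‑BuLi, THF, −78 °C
Reagents that add atoms: none
Why: Still–Wittig [2,3]‑sigmatropic rearrangement: tin–lithium exchange gives the α‑alkoxymethyllithium, which bonds to C5 on the ring face from which the C1–O bond departs (suprafacial), so the 1S carbinol is relayed to the C5 stereocenter (1R in this compound) and the alkene moves to C1=C10.

Step 4
Reactants: 4 [(1R)‑2,6,6‑trimethylcyclohex‑2‑en‑1‑yl]methanol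
Product: 5 (1R)‑2,6,6‑trimethylcyclohex‑2‑ene‑1‑carbaldehyde
Conditions: Pr4N[RuO4] (5 mol %), N‑methylmorpholine N‑oxide, 4 Å MS, CH2Cl2, 0 °C
Reagents that add atoms: none
Why: Ley–Griffith oxidation of the primary alcohol under neutral conditions, which avoids epimerisation at C5 and migration of the β,γ‑alkene into conjugation.

Step 5
Reactants: 5 (1R)‑2,6,6‑trimethylcyclohex‑2‑ene‑1‑carbaldehyde
Product: 6 (1R)‑2‑iodo‑1‑[(1R)‑2,6,6‑trimethylcyclohex‑2‑en‑1‑yl]ethan‑1‑ol
Conditions: CH2I2, MeLi·LiBr (added last), THF–Et2O, −78 °C; AcOH, −78 °C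
Reagents that add atoms: diiodomethane, ICI
Why: Halomethyllithium carbonyl addition: iodomethyllithium made in the flask by iodine–lithium exchange adds to the aldehyde, and Felkin–Anh control (nucleophile anti to the quaternary C4 arm, passing H‑5 on the pseudoaxial formyl rotamer) should set C6 as 1R, while the cold acetic acid quench keeps the iodohydrin from closing to the epoxide.

Step 6
Reactants: 6 (1R)‑2‑iodo‑1‑[(1R)‑2,6,6‑trimethylcyclohex‑2‑en‑1‑yl]ethan‑1‑ol
Product: 7 tert‑butyl{(1R)‑2‑iodo‑1‑[(1R)‑2,6,6‑trimethylcyclohex‑2‑en‑1‑yl]ethoxy}dimethylsilane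
Conditions: TBSOTf, 2,6‑lutidine, CH2Cl2, −78 → 0 °C
Reagents that add atoms: tert‑butyldimethylsilyl triflate, CC(C)(C)[Si](C)(C)OS(=O)(=O)C(F)(F)F
Why: Silylation of the hindered secondary alcohol with a silyl triflate and a non‑nucleophilic base, which protects C6–OH through the oxidation, alkylation and reduction steps.

Step 7
Reactants: 7 tert‑butyl{(1R)‑2‑iodo‑1‑[(1R)‑2,6,6‑trimethylcyclohex‑2‑en‑1‑yl]ethoxy}dimethylsilane
Product: 8 (4R)‑4‑[(1R)‑1‑{[tert‑butyl(dimethyl)silyl]oxy}‑2‑iodoethyl]‑3,5,5‑trimethylcyclohex‑2‑en‑1‑one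
Conditions: CrO3, 3,5‑dimethylpyrazole, CH2Cl2, −20 °C
Reagents that add atoms: chromium trioxide, O=[Cr](=O)=O
Why: Allylic oxidation of the only ring methylene next to the C1=C10 alkene (C2) to the enone, as established for α‑ionone‑type rings; the C10 methyl and the hindered tertiary C5–H should react more slowly, and the iodide and silyl ether are inert.

Step 8
Reactants: 9 furan‑3‑ylmethanol
Product: 10 3‑(bromomethyl)furan
Conditions: PBr3, pyridine (cat.), Et2O, 0 °C; used at once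
Reagents that add atoms: phosphorus tribromide, BrP(Br)Br
Why: Conversion of the primary alcohol into the bromide by SN2 displacement on the phosphite ester; the labile bromide is not stored.

Step 9
Reactants: 11 ethyl acetoacetate, 10 3‑(bromomethyl)furan
Product: 12 ethyl 5‑(furan‑3‑yl)‑3‑oxopentanoate
Conditions: NaH, THF, 0 °C; n‑BuLi, 0 °C; then 10, 0 °C → rt
Reagents that add atoms: none
Why: γ‑Alkylation of the acetoacetate dianion, in which the more basic terminal carbanion attacks the furylmethyl bromide and gives the C9–C11–C12–furan chain.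

Step 10
Reactants: 8 (4R)‑4‑[(1R)‑1‑{[tert‑butyl(dimethyl)silyl]oxy}‑2‑iodoethyl]‑3,5,5‑trimethylcyclohex‑2‑en‑1‑one, 12 ethyl 5‑(furan‑3‑yl)‑3‑oxopentanoate
Product: 13 ethyl 2‑[(2S)‑2‑{[tert‑butyl(dimethyl)silyl]oxy}‑2‑[(1R)‑2,6,6‑trimethyl‑4‑oxocyclohex‑2‑en‑1‑yl]ethyl]‑5‑(furan‑3‑yl)‑3‑oxopentanoate (mixture at the carbon between the carbonyls)
Conditions: NaH (1 equiv, on 12), THF–DMF, 0 → 50 °C
Reagents that add atoms: none
Why: Acetoacetic ester C‑alkylation with the primary iodide forms C7–C8; the weakly basic aprotic enolate leaves the enone γ‑hydrogen at C5 and the silyl ether untouched and does not add to the hindered enone (such additions are reversible), and the new C8 center is inconsequential because it becomes sp2 in step 11.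

Step 11
Reactants: 13 ethyl 2‑[(2S)‑2‑{[tert‑butyl(dimethyl)silyl]oxy}‑2‑[(1R)‑2,6,6‑trimethyl‑4‑oxocyclohex‑2‑en‑1‑yl]ethyl]‑5‑(furan‑3‑yl)‑3‑oxopentanoate
Product: 14 ethyl (2E)‑2‑[(2S)‑2‑{[tert‑butyl(dimethyl)silyl]oxy}‑2‑[(1R)‑2,6,6‑trimethyl‑4‑oxocyclohex‑2‑en‑1‑yl]ethyl]‑5‑(furan‑3‑yl)‑3‑[(trifluoromethanesulfonyl)oxy]pent‑2‑enoate
Conditions: Tf2O, aq. Me4NOH, toluene, 0 °C
Reagents that add atoms: triflic anhydride, O=S(=O)(OS(=O)(=O)C(F)(F)F)C(F)(F)F
Why: O‑Triflation of the β‑keto ester enolate; with the non‑chelating Me4N+ counter‑ion the enolate oxygen sits anti to the ester carbonyl, so the (E)‑enol triflate (triflate cis to the C7 chain) is expected, as in known E‑selective triflations of acyclic β‑keto esters.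

Step 12
Reactants: 14 ethyl (2E)‑2‑[(2S)‑2‑{[tert‑butyl(dimethyl)silyl]oxy}‑2‑[(1R)‑2,6,6‑trimethyl‑4‑oxocyclohex‑2‑en‑1‑yl]ethyl]‑5‑(furan‑3‑yl)‑3‑[(trifluoromethanesulfonyl)oxy]pent‑2‑enoate
Product: 15 ethyl (4S,4aR,8aS)‑4‑{[tert‑butyl(dimethyl)silyl]oxy}‑1‑[2‑(furan‑3‑yl)ethyl]‑5,5,8a‑trimethyl‑7‑oxo‑3,4,4a,5,6,7,8,8a‑octahydronaphthalene‑2‑carboxylate
Conditions: Pd(OAc)2 (10 mol %), PPh3 (25 mol %), HCO2Na (1.5 equiv), degassed DMF, 70 °C
Reagents that add atoms: none
Why: Zerovalent palladium, formed in the flask from Pd(OAc)2 and PPh3, inserts into the C9–OTf bond, the alkenylpalladium adds syn across the enone C10=C1 bond with C9 bonding to the β‑carbon C10, and the resulting palladium enolate, which cannot undergo β‑hydride elimination because both carbons flanking the C2 carbonyl (C1 and C3) are attached to quaternary carbons (C10 and C4), is intercepted by formate (decarboxylation to a palladium hydride, then C1–H formation). The closest known reaction type is the intramolecular reductive Heck (conjugate‑addition‑type) cyclization of alkenyl or aryl (pseudo)halides onto β‑substituted cyclohexenones that forges quaternary carbons. Ring B closes in the 6‑exo‑trig mode (C10 inside the new ring, C1 outside). The new quaternary stereocenter C10 is controlled by C5: A(1,2) strain with the C10 methyl keeps the C6 side chain pseudoaxial on one face of the enone, so the three‑atom tether C6–C7–C8 can deliver C9 only to that face, which gives the cis ring fusion with the C10 methyl syn to H‑5. The step needs the palladium at C9 to be cis to C7, which the (E)‑triflate from step 11 secures, and it needs carbopalladation to outrun direct formate reduction of the alkenylpalladium, which the intramolecular six‑membered transition state and the slow hydride release from sparingly soluble HCO2Na should secure.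

Step 13
Reactants: 15 ethyl (4S,4aR,8aS)‑4‑{[tert‑butyl(dimethyl)silyl]oxy}‑1‑[2‑(furan‑3‑yl)ethyl]‑5,5,8a‑trimethyl‑7‑oxo‑3,4,4a,5,6,7,8,8a‑octahydronaphthalene‑2‑carboxylate
Product: 16 (2S,4aR,5S,8aS)‑5‑{[tert‑butyl(dimethyl)silyl]oxy}‑8‑[2‑(furan‑3‑yl)ethyl]‑7‑(hydroxymethyl)‑4,4,8a‑trimethyl‑1,2,3,4,4a,5,6,8a‑octahydronaphthalen‑2‑ol
Conditions: i‑Bu2AlH (5 equiv), CH2Cl2, −78 → 0 °C; aq. potassium sodium tartrate work‑up
Reagents that add atoms: none
Why: i‑Bu2AlH reduces the conjugated ester to the C17 allylic alcohol and the C2 ketone to the carbinol; in the cis‑fused bicycle ring B folds under one face of ring A (C9 and one C4 methyl flank the carbonyl there), so hydride should arrive from the exposed face that carries the C10 methyl and H‑5 and give the 2S alcohol, trans to the C10 methyl.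

Step 14
Reactants: 16 (2S,4aR,5S,8aS)‑5‑{[tert‑butyl(dimethyl)silyl]oxy}‑8‑[2‑(furan‑3‑yl)ethyl]‑7‑(hydroxymethyl)‑4,4,8a‑trimethyl‑1,2,3,4,4a,5,6,8a‑octahydronaphthalen‑2‑ol
Product: 17 (2S,4aR,5S,8aS)‑8‑[2‑(furan‑3‑yl)ethyl]‑7‑(hydroxymethyl)‑4,4,8a‑trimethyl‑1,2,3,4,4a,5,6,8a‑octahydronaphthalene‑2,5‑diol
Conditions: Bu4NF, THF, rt
Reagents that add atoms: none
Why: Fluoride cleaves the secondary silyl ether through Si–F bond formation; the furan, the alkene and the free hydroxyls are unaffected.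

Step 15
Reactants: 17 (2S,4aR,5S,8aS)‑8‑[2‑(furan‑3‑yl)ethyl]‑7‑(hydroxymethyl)‑4,4,8a‑trimethyl‑1,2,3,4,4a,5,6,8a‑octahydronaphthalene‑2,5‑diol
Product: 19 4‑{2‑[(4S,4aR,7S,8aS)‑4,7‑dihydroxy‑2‑(hydroxymethyl)‑5,5,8a‑trimethyl‑3,4,4a,5,6,7,8,8a‑octahydronaphthalen‑1‑yl]ethyl}furan‑2(5H)‑one (target), via γ‑hydroxybutenolide 18 (not isolated)
Conditions: O2, visible light, meso‑tetraphenylporphyrin (cat.), i‑Pr2NEt, CH2Cl2, −78 °C; then NaBH4, EtOH, 0 °C; mildly acidic work‑up
Reagents that add atoms: dioxygen, O=O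
Why: Singlet oxygen adds [4+2] to the 3‑alkylfuran and the hindered amine removes the less hindered bridgehead hydrogen of the endoperoxide, which gives the 4‑alkyl‑5‑hydroxybutenolide regioselectively; NaBH4 then reduces its open hydroxy‑aldehyde form and the hydroxy acid relactonizes to the 4‑substituted furan‑2(5H)‑one, the furan being expected to react with singlet oxygen faster than the hindered tetrasubstituted C8=C9 alkene, as in late‑stage furan photooxygenations next to tetrasubstituted cyclohexene alkenes.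

**Compound list**

1 | 2,4,4‑trimethylcyclohex‑2‑en‑1‑one | CC1=CC(C)(C)CCC1=O | starting material
2 | (1S)‑2,4,4‑trimethylcyclohex‑2‑en‑1‑ol | O[C@@H]1C(C)=CC(C)(C)CC1 | intermediate
3 | tributyl({[(1S)‑2,4,4‑trimethylcyclohex‑2‑en‑1‑yl]oxy}methyl)stannane | CCCC[Sn](CCCC)(CCCC)CO[C@@H]1C(C)=CC(C)(C)CC1 | intermediate
4 | [(1R)‑2,6,6‑trimethylcyclohex‑2‑en‑1‑yl]methanol | OC[C@H]1C(C)=CCCC1(C)C | intermediate
5 | (1R)‑2,6,6‑trimethylcyclohex‑2‑ene‑1‑carbaldehyde | O=C[C@H]1C(C)=CCCC1(C)C | intermediate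
6 | (1R)‑2‑iodo‑1‑[(1R)‑2,6,6‑trimethylcyclohex‑2‑en‑1‑yl]ethan‑1‑ol | IC[C@H](O)[C@H]1C(C)=CCCC1(C)C | intermediate
7 | tert‑butyl{(1R)‑2‑iodo‑1‑[(1R)‑2,6,6‑trimethylcyclohex‑2‑en‑1‑yl]ethoxy}dimethylsilane | IC[C@H](O[Si](C)(C)C(C)(C)C)[C@H]1C(C)=CCCC1(C)C | intermediate
8 | (4R)‑4‑[(1R)‑1‑{[tert‑butyl(dimethyl)silyl]oxy}‑2‑iodoethyl]‑3,5,5‑trimethylcyclohex‑2‑en‑1‑one | IC[C@H](O[Si](C)(C)C(C)(C)C)[C@H]1C(C)=CC(=O)CC1(C)C | intermediate
9 | furan‑3‑ylmethanol | OCc1ccoc1 | starting material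
10 | 3‑(bromomethyl)furan | BrCc1ccoc1 | intermediate
11 | ethyl acetoacetate | CCOC(=O)CC(C)=O | starting material
12 | ethyl 5‑(furan‑3‑yl)‑3‑oxopentanoate | CCOC(=O)CC(=O)CCc1ccoc1 | intermediate
13 | ethyl 2‑[(2S)‑2‑{[tert‑butyl(dimethyl)silyl]oxy}‑2‑[(1R)‑2,6,6‑trimethyl‑4‑oxocyclohex‑2‑en‑1‑yl]ethyl]‑5‑(furan‑3‑yl)‑3‑oxopentanoate | CCOC(=O)C(C[C@H](O[Si](C)(C)C(C)(C)C)[C@H]1C(C)=CC(=O)CC1(C)C)C(=O)CCc1ccoc1 | intermediate
14 | ethyl (2E)‑2‑[(2S)‑2‑{[tert‑butyl(dimethyl)silyl]oxy}‑2‑[(1R)‑2,6,6‑trimethyl‑4‑oxocyclohex‑2‑en‑1‑yl]ethyl]‑5‑(furan‑3‑yl)‑3‑[(trifluoromethanesulfonyl)oxy]pent‑2‑enoate | CCOC(=O)/C(C[C@H](O[Si](C)(C)C(C)(C)C)[C@H]1C(C)=CC(=O)CC1(C)C)=C(/OS(=O)(=O)C(F)(F)F)CCc1ccoc1 | intermediate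
15 | ethyl (4S,4aR,8aS)‑4‑{[tert‑butyl(dimethyl)silyl]oxy}‑1‑[2‑(furan‑3‑yl)ethyl]‑5,5,8a‑trimethyl‑7‑oxo‑3,4,4a,5,6,7,8,8a‑octahydronaphthalene‑2‑carboxylate | CC1(C)CC(=O)C[C@]2(C)C(CCc3ccoc3)=C(C(=O)OCC)C[C@H](O[Si](C)(C)C(C)(C)C)[C@H]12 | intermediate
16 | (2S,4aR,5S,8aS)‑5‑{[tert‑butyl(dimethyl)silyl]oxy}‑8‑[2‑(furan‑3‑yl)ethyl]‑7‑(hydroxymethyl)‑4,4,8a‑trimethyl‑1,2,3,4,4a,5,6,8a‑octahydronaphthalen‑2‑ol | CC1(C)C[C@H](O)C[C@]2(C)C(CCc3ccoc3)=C(CO)C[C@H](O[Si](C)(C)C(C)(C)C)[C@H]12 | intermediate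
17 | (2S,4aR,5S,8aS)‑8‑[2‑(furan‑3‑yl)ethyl]‑7‑(hydroxymethyl)‑4,4,8a‑trimethyl‑1,2,3,4,4a,5,6,8a‑octahydronaphthalene‑2,5‑diol | CC1(C)C[C@H](O)C[C@]2(C)C(CCc3ccoc3)=C(CO)C[C@H](O)[C@H]12 | intermediate
18 | 4‑{2‑[(4S,4aR,7S,8aS)‑4,7‑dihydroxy‑2‑(hydroxymethyl)‑5,5,8a‑trimethyl‑3,4,4a,5,6,7,8,8a‑octahydronaphthalen‑1‑yl]ethyl}‑5‑hydroxyfuran‑2(5H)‑one (mixture at the hemiacetal carbon) | CC1(C)C[C@H](O)C[C@]2(C)C(CCC3=CC(=O)OC3O)=C(CO)C[C@H](O)[C@H]12 | intermediate
19 | 4‑{2‑[(4S,4aR,7S,8aS)‑4,7‑dihydroxy‑2‑(hydroxymethyl)‑5,5,8a‑trimethyl‑3,4,4a,5,6,7,8,8a‑octahydronaphthalen‑1‑yl]ethyl}furan‑2(5H)‑one | CC1(C)C[C@H](O)C[C@]2(C)C(CCC3=CC(=O)OC3)=C(CO)C[C@H](O)[C@H]12 | target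

**Step count and risks**

Total steps: 15. Longest linear sequence: 13 (steps 1–7 and 10–15; steps 8–9 make the side‑chain fragment).

Step 12. The alkenylpalladium may be reduced by formate before it inserts into the hindered β,β‑disubstituted enone, or insertion may stall and the triflate be lost by hydrolysis. The fallback sets out from β‑keto ester 13 and closes the same bond by a ketyl–enone reductive cyclization with SmI2 (THF, HMPA, t‑BuOH, −78 °C). The chelated ketyl at C9 adds to the enone β‑carbon C10 in the 6‑exo mode, cis‑fused for the same tether reason, and should give the cyclized tertiary β‑hydroxy ester F1 as a mixture at the two carbons that become sp2. Dehydration across C8–C9 toward the acidic ester α‑hydrogen (SOCl2, pyridine, or Burgess reagent) comes back to the route at 15.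

Step 11. Loss of E/Z control in the O‑sulfonylation would leave part of the material with the leaving group trans to the C7 chain, which cannot cyclize through palladium. The fallback sets out from 13 and makes the β‑bromo enoate F2 as an E/Z mixture (Ph3PBr2, Et3N, CH2Cl2). It is then cyclized by a tin hydride radical reaction (Bu3SnH by slow addition, AIBN, benzene, 80 °C). The σ‑vinyl radical at C9 inverts rapidly, so both isomers should funnel through 6‑exo addition to C10 and come back to the route at 15.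

Step 5. Poor facial selectivity in the addition to the aldehyde (weak discrimination between the C4 and C10 arms in the Felkin–Anh transition state) would erode or invert the C6 configuration. The fallback sets out from 5 and replaces substrate control by reagent control. Chloromethyllithium (ICH2Cl, MeLi·LiBr, −78 °C) gives the epimeric chlorohydrin mixture F3. Dess–Martin oxidation gives the chloromethyl ketone F4. CBS reduction with the (R)‑oxazaborolidine and BH3·SMe2 sets C6 and gives the (1R)‑chlorohydrin F5. Finkelstein exchange (NaI, acetone) comes back to the route at 6.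

**Further compounds**

F1 | step 12 | ethyl (4S,4aR,8aS)‑4‑{[tert‑butyl(dimethyl)silyl]oxy}‑1‑[2‑(furan‑3‑yl)ethyl]‑1‑hydroxy‑5,5,8a‑trimethyl‑7‑oxodecahydronaphthalene‑2‑carboxylate (mixture at C1 and C2) | CC1(C)CC(=O)C[C@]2(C)C(O)(CCc3ccoc3)C(C(=O)OCC)C[C@H](O[Si](C)(C)C(C)(C)C)[C@H]12
F2 | step 11 | ethyl 3‑bromo‑2‑[(2S)‑2‑{[tert‑butyl(dimethyl)silyl]oxy}‑2‑[(1R)‑2,6,6‑trimethyl‑4‑oxocyclohex‑2‑en‑1‑yl]ethyl]‑5‑(furan‑3‑yl)pent‑2‑enoate (E/Z mixture) | CCOC(=O)C(C[C@H](O[Si](C)(C)C(C)(C)C)[C@H]1C(C)=CC(=O)CC1(C)C)=C(Br)CCc1ccoc1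
F3 | step 5 | 2‑chloro‑1‑[(1R)‑2,6,6‑trimethylcyclohex‑2‑en‑1‑yl]ethan‑1‑ol (mixture at the carbinol carbon) | ClCC(O)[C@H]1C(C)=CCCC1(C)C
F4 | step 5 | 2‑chloro‑1‑[(1R)‑2,6,6‑trimethylcyclohex‑2‑en‑1‑yl]ethan‑1‑one | ClCC(=O)[C@H]1C(C)=CCCC1(C)C
F5 | step 5 | (1R)‑2‑chloro‑1‑[(1R)‑2,6,6‑trimethylcyclohex‑2‑en‑1‑yl]ethan‑1‑ol | ClC[C@H](O)[C@H]1C(C)=CCCC1(C)C
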